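**Plan**

- Cuts: the lactone Cα–CH2(ring B) bond, the ring C C5–CH2 bond to the lactone β-carbon, O1–C2 of the dihydrobenzofuran, the two aldol bonds C3–C2 (ring C/ring D half) and C8–C7 (glycerol unit), and the C8–O–ring B ether.
- Forward: arylacetyl imide aldol → triol 13 → furan ring closure → aryl Grignard opening of a cyclopropane-fused butyrolactone (the lactone ring arrives intact) → trans alkylation with the ring A/ring B benzylic bromide → desilylation and hydrogenolysis.
- Enabling feature: C2 of the dihydrobenzofuran is benzylic to guaiacyl ring D, whose para oxygen O-4 can take up a positive charge at C2 (a quinone-methide-like oxocarbenium ion); the phenolic oxygen O1 on C7a of ring C is placed to close the five-membered ring O1–C7a–C3a–C3–C2 onto it.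
- Stereochemistry: C3 from an (S)-4-benzyloxazolidinone boron aldol; C2 from C3 (trans, thermodynamic) in the key step; lactone Cβ from (R)-epichlorohydrin; lactone Cα from Cβ (anti alkylation); glycerol C8 from an (R)-4-benzyloxazolidinone glycolate aldol; C7 by Mitsunobu inversion of the syn adduct.

Key step: step 8

Remark on labels: ring A is the guaiacyl ring of the glycerol unit (C7 benzylic, C8 ether carbon, C9 primary), ring B the aryl ether ring on the lactone α-CH2, ring C the benzo ring of the dihydrobenzofuran and ring D its 2-aryl group. The target is the erythro (7R,8S) glycerol ether, the (3R,4R)-trans lactone and the (2S,3R)-trans dihydrobenzofuran.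

Assumption: compounds 1, 6, 9, 16, 17, 22 and 23 are taken as catalogue compounds; 23 would otherwise be one N-acylation of (R)-4-benzyloxazolidin-2-one with chloroacetyl chloride.

**Route**

Step 1
Reactants: 1 5-bromo-2-hydroxy-3-methoxybenzaldehyde
Product: 2 2-(allyloxy)-5-bromo-3-methoxybenzaldehyde
Conditions: allyl bromide, K2CO3, DMF, rt
Reagents that add atoms: allyl bromide, C=CCBr
Why: Williamson etherification of the phenoxide; the allyl ether is inert to ylide, aqueous acid, chlorite, boron triflate and borohydride and comes off later under neutral conditions, so the acid-labile benzylic carbinol of the cyclisation precursor survives until step 8.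

Step 2
Reactants: 2 2-(allyloxy)-5-bromo-3-methoxybenzaldehyde
Product: 3 2-(allyloxy)-5-bromo-1-methoxy-3-(2-methoxyethenyl)benzene (E/Z mixture)
Conditions: Ph3P(CH2OMe)Cl, KOt-Bu, THF, 0 °C → rt
Reagents that add atoms: (methoxymethyl)triphenylphosphonium chloride, COC[P+](c1ccccc1)(c1ccccc1)c1ccccc1.[Cl-]
Why: Wittig methoxymethylenation (one-carbon homologation) of an unhindered aryl aldehyde; the E/Z ratio is immaterial because both enol ethers hydrolyse to the same aldehyde.

Step 3
Reactants: 3 2-(allyloxy)-5-bromo-1-methoxy-3-(2-methoxyethenyl)benzene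
Product: 5 2-[2-(allyloxy)-5-bromo-3-methoxyphenyl]acetic acid, via arylacetaldehyde 4 (not isolated)
Conditions: 2 M HCl, THF, 50 °C; then NaClO2, NaH2PO4, 2-methyl-2-butene, t-BuOH/H2O, 0 °C → rt
Reagents that add atoms: water, O; sodium chlorite, [Na+].[O-]Cl=O
Why: Acid hydrolysis of the enol ether gives the enolisable arylacetaldehyde, which is oxidised without purification by the Pinnick oxidation, whose hypochlorite by-product is trapped by 2-methyl-2-butene so that the allyl ether and the electron-rich ring are spared.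

Step 4
Reactants: 5 2-[2-(allyloxy)-5-bromo-3-methoxyphenyl]acetic acid; 6 (S)-4-benzyloxazolidin-2-one
Product: 8 (S)-3-{2-[2-(allyloxy)-5-bromo-3-methoxyphenyl]acetyl}-4-benzyloxazolidin-2-one, via mixed pivalic anhydride 7 (not isolated)
Conditions: PivCl, Et3N, THF, −20 °C; then LiCl, 6, −20 °C → rt
Reagents that add atoms: none
Why: N-Acylation of the oxazolidinone by the mixed pivalic anhydride under LiCl/Et3N activation, the hindered pivaloyl carbonyl directing attack to the arylacetyl carbonyl.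

Step 5
Reactants: 8 (S)-3-(arylacetyl)-4-benzyloxazolidin-2-one; 9 4-(benzyloxy)-3-methoxybenzaldehyde
Product: 11 (2S,3S)-syn aldol imide, via dibutylboron Z-enolate 10 (not isolated)
Conditions: n-Bu2BOTf, i-Pr2NEt, CH2Cl2, −78 → 0 °C; 9, −78 → 0 °C; pH 7 buffer, MeOH, 30% H2O2, 0 °C
Reagents that add atoms: none
Why: Evans syn aldol reaction: soft enolisation gives the Z boron enolate, which reacts through a Zimmerman–Traxler chair on the face opposite the auxiliary benzyl group, setting the α-carbon (the future C3) as S in the imide (R after reduction), while the carbinol carbon formed with it is erased in step 8.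

Step 6
Reactants: 11 (2S,3S)-syn aldol imide
Product: 12 (1S,2R)-2-[2-(allyloxy)-5-bromo-3-methoxyphenyl]-1-[4-(benzyloxy)-3-methoxyphenyl]propane-1,3-diol
Conditions: LiBH4, MeOH (1 equiv), THF, 0 °C
Reagents that add atoms: none
Why: Reductive cleavage of the N-acyl oxazolidinone with LiBH4 gives the primary alcohol and returns the auxiliary without touching either stereocentre, the aryl bromide or the allyl ether.

Step 7
Reactants: 12 allyl-protected diol
Product: 13 4-bromo-2-[(1S,2R)-1-[4-(benzyloxy)-3-methoxyphenyl]-1,3-dihydroxypropan-2-yl]-6-methoxyphenol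
Conditions: Pd(PPh3)4 (5 mol %), morpholine, THF, rt
Reagents that add atoms: none
Why: Tsuji–Trost-type deallylation: zerovalent palladium ionises the aryl allyl ether to a π-allyl complex that is trapped by morpholine, under neutral conditions at room temperature where the aryl bromide does not undergo oxidative addition.

Step 8
Reactants: 13 4-bromo-2-[(1S,2R)-1-[4-(benzyloxy)-3-methoxyphenyl]-1,3-dihydroxypropan-2-yl]-6-methoxyphenol
Product: 14 [(2S,3R)-2-[4-(benzyloxy)-3-methoxyphenyl]-5-bromo-7-methoxy-2,3-dihydro-1-benzofuran-3-yl]methanol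
Conditions: p-TsOH·H2O (10 mol %), CH2Cl2 (0.02 M), 0 °C → rt, short reaction time; NaHCO3 quench
Reagents that add atoms: none
Why: Protonation of the benzylic hydroxyl of 13 and loss of water give a C2 cation delocalised onto O-4 of ring D (an O-benzyl para-quinone-methide oxocarbenium ion), and the ring C phenol oxygen O1 adds to C2 to form the O1–C2 bond; the closest known reaction type is the acid-catalysed cyclodehydration of 2-(2-hydroxyaryl)-1-arylpropane-1,3-diols to trans-2-aryl-3-hydroxymethyl-2,3-dihydrobenzofurans, an SN1 etherification of a para-alkoxybenzyl alcohol. The furan ring closes in a 5-exo-trig mode, O1 attacking the trigonal C2 whose π bond to ring D lies outside the ring O1–C7a–C3a–C3–C2. The new C2 centre is controlled by the existing C3 centre: the aryl group ends up on the face away from CH2OH, and because ionisation is reversible under the acid the more stable 2,3-trans isomer (2S,3R) should accumulate whichever carbinol epimer of 13 is used. The step needs selectivity for the phenol over the primary alcohol, secured because attack by the primary oxygen would give a strained oxetane that reopens, and it needs suppression of fragmentation with loss of formaldehyde to a stilbene, which dilution, low temperature and short exposure address. The benzyl ether, the aryl bromide and the methyl ethers are inert to catalytic sulfonic acid at this temperature.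

Step 9
Reactants: 14 dihydrobenzofuran alcohol
Product: 15 tert-butyldiphenylsilyl ether of 14
Conditions: TBDPSCl, imidazole, DMF, rt
Reagents that add atoms: tert-butyl(chloro)diphenylsilane, CC(C)(C)[Si](Cl)(c1ccccc1)c1ccccc1
Why: Imidazole-promoted silylation of the only free hydroxyl with a group chosen to withstand Grignard formation, hot LiCl/DMSO and lithium amide base.

Step 10
Reactants: 16 (R)-epichlorohydrin; 17 diethyl malonate
Product: 18 ethyl (1S,5R)-2-oxo-3-oxabicyclo[3.1.0]hexane-1-carboxylate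
Conditions: NaOEt, EtOH, reflux
Reagents that add atoms: none
Why: Tandem alkylation–cyclopropanation–lactonisation: the malonate anion opens the epoxide at CH2, the alkoxide closes a new epoxide by displacing chloride, the malonate carbanion opens it in a 3-exo-tet step with inversion and the released alkoxide lactonises, so that (R)-epichlorohydrin gives the (1S,5R) bicycle.

Step 11
Reactants: 15 silyl-protected aryl bromide; 18 ethyl (1S,5R)-2-oxo-3-oxabicyclo[3.1.0]hexane-1-carboxylate
Product: 20 ethyl (4R)-4-(arylmethyl)-2-oxooxolane-3-carboxylate (C3 epimers), via arylmagnesium bromide 19 (not isolated)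
Conditions: Mg turnings, LiCl, THF, 40 °C; then CuI (10 mol %), 18, THF, −40 → 0 °C; cold 1 M HCl
Reagents that add atoms: none
Why: Magnesium insertion gives the aryl Grignard reagent and CuI-catalysed homoconjugate addition opens the doubly acceptor-activated cyclopropane at its CH2 carbon, so the ring C carbon that carried bromine becomes bonded to the new benzylic CH2 while the lactone β-centre (R) is carried over untouched from 18.

Step 12
Reactants: 20 ethyl (4R)-4-(arylmethyl)-2-oxooxolane-3-carboxylate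
Product: 21 (4R)-4-(arylmethyl)oxolan-2-one
Conditions: LiCl, H2O, DMSO, 140 °C
Reagents that add atoms: none
Why: Krapcho dealkoxycarbonylation of the malonate-type ester; the β-centre is not involved and both α-epimers give the same lactone.

Step 13
Reactants: 22 methyl 4-hydroxy-3-methoxybenzoate; 23 (R)-4-benzyl-3-(chloroacetyl)oxazolidin-2-one
Product: 24 methyl 4-{2-[(4R)-4-benzyl-2-oxooxazolidin-3-yl]-2-oxoethoxy}-3-methoxybenzoate
Conditions: K2CO3, NaI (10 mol %), acetone, rt → 45 °C
Reagents that add atoms: none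
Why: Williamson ether synthesis: the phenoxide displaces halide (iodide formed in situ by halide exchange) at the carbon α to the imide carbonyl, an SN2 reaction much faster than acyl transfer from the imide.

Step 14
Reactants: 24 aryloxyacetyl imide; 9 4-(benzyloxy)-3-methoxybenzaldehyde
Product: 26 (2R,3S)-syn glycolate aldol imide, via dibutylboron Z-enolate 25 (not isolated)
Conditions: n-Bu2BOTf, i-Pr2NEt, CH2Cl2, −78 → 0 °C; 9, −78 → 0 °C; pH 7 buffer, MeOH, 30% H2O2, 0 °C
Reagents that add atoms: none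
Why: Evans syn glycolate aldol reaction through the Z boron enolate and a Zimmerman–Traxler chair, the (R)-benzyl group of the auxiliary fixing the aryloxy-bearing carbon (future C8, S after reduction) and the carbinol carbon C7 as S.

Step 15
Reactants: 26 (2R,3S)-syn glycolate aldol imide
Product: 27 methyl 4-{[(1S,2S)-1-[4-(benzyloxy)-3-methoxyphenyl]-1,3-dihydroxypropan-2-yl]oxy}-3-methoxybenzoate (threo)
Conditions: NaBH4, THF/H2O (3:1), 0 °C → rt
Reagents that add atoms: none
Why: NaBH4 in aqueous THF reduces the activated imide carbonyl to the primary alcohol and releases the auxiliary, whereas the aryl methyl ester is inert to this reagent.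

Step 16
Reactants: 27 threo diol
Product: 28 C9 tert-butyldimethylsilyl ether of 27
Conditions: TBSCl (1.05 equiv), imidazole, CH2Cl2, 0 °C
Reagents that add atoms: tert-butyl(chloro)dimethylsilane, CC(C)(C)[Si](C)(C)Cl
Why: Silylation discriminates the primary hydroxyl from the secondary benzylic hydroxyl, which is flanked by the aryl ring and the aryloxy-bearing carbon.

Step 17
Reactants: 28 (7S,8S) mono-silyl ether
Product: 29 (7R,8S) 4-nitrobenzoate
Conditions: 4-nitrobenzoic acid, PPh3, DIAD, THF, 0 °C → rt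
Reagents that add atoms: 4-nitrobenzoic acid, OC(=O)c1ccc(cc1)[N+](=O)[O-]
Why: Mitsunobu esterification: the alkoxyphosphonium ion of the C7 hydroxyl is displaced by 4-nitrobenzoate with inversion (SN2), converting the threo (7S,8S) series into the erythro (7R,8S) series.

Step 18
Reactants: 29 (7R,8S) 4-nitrobenzoate
Product: 30 (7R,8S) C7 alcohol (erythro)
Conditions: K2CO3, MeOH, 0 °C → rt
Reagents that add atoms: none
Why: Base-catalysed transesterification removes the activated 4-nitrobenzoate by acyl–oxygen cleavage, so C7 keeps its configuration, while methanolysis of the ring B methyl ester is degenerate and the silyl ether is stable.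

Step 19
Reactants: 30 (7R,8S) C7 alcohol
Product: 31 C7,C9-bis(tert-butyldimethylsilyl) ether
Conditions: TBSOTf, 2,6-lutidine, CH2Cl2, −78 → 0 °C
Reagents that add atoms: tert-butyldimethylsilyl trifluoromethanesulfonate, CC(C)(C)[Si](C)(C)OS(=O)(=O)C(F)(F)F
Why: Silylation with a silyl triflate and a hindered pyridine base protects the encumbered secondary benzylic alcohol at low temperature.

Step 20
Reactants: 31 bis-silyl methyl ester
Product: 32 ring B benzylic alcohol
Conditions: i-Bu2AlH (2.5 equiv), CH2Cl2, −78 °C; aqueous potassium sodium tartrate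
Reagents that add atoms: none
Why: Hydride reduction of the aryl methyl ester to the benzylic alcohol with i-Bu2AlH, to which silyl and benzyl ethers are inert.

Step 21
Reactants: 32 ring B benzylic alcohol
Product: 33 ring B benzylic bromide
Conditions: CBr4, PPh3, 2,6-lutidine, CH2Cl2, 0 °C
Reagents that add atoms: carbon tetrabromide, BrC(Br)(Br)Br
Why: Appel bromination of the primary benzylic alcohol under buffered, non-acidic conditions that leave the benzylic silyl ether alone; the bromide is used at once.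

Step 22
Reactants: 21 (4R)-4-(arylmethyl)oxolan-2-one; 33 ring B benzylic bromide
Product: 35 fully protected (3R,4R)-trans lactone, via lithium lactone enolate 34 (not isolated)
Conditions: LiN(SiMe3)2, THF, −78 °C; then 33, DMPU, −78 → −40 °C
Reagents that add atoms: none
Why: Alkylation of the lithium enolate of a β-substituted butyrolactone with a benzylic bromide occurs on the face anti to the β-substituent, giving the 3,4-trans lactone and setting Cα as R under substrate control.

Step 23
Reactants: 35 fully protected lactone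
Product: 36 di-O-benzyl triol
Conditions: Bu4NF, AcOH, THF, 0 °C → rt
Reagents that add atoms: none
Why: Fluoride-mediated desilylation, buffered with acetic acid so that the lactone is neither opened nor epimerised, removes the two tert-butyldimethylsilyl groups and the tert-butyldiphenylsilyl group.

Step 24
Reactants: 36 di-O-benzyl triol
Product: 37 CNP0298853.1
Conditions: H2 (1 atm), palladium on carbon (10 wt % Pd), EtOAc/MeOH, rt, stopped at two equivalents of H2
Reagents that add atoms: none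
Why: Hydrogenolysis of the two aryl benzyl ethers over palladium at atmospheric pressure is much faster than cleavage of the benzylic C–O bonds of the dihydrobenzofuran and of the C7 carbinol, so the reaction is stopped once the calculated amount of hydrogen is taken up.

**Compound list**

1 | 5-bromo-2-hydroxy-3-methoxybenzaldehyde | COc1cc(Br)cc(C=O)c1O | starting material
2 | 2-(allyloxy)-5-bromo-3-methoxybenzaldehyde | COc1cc(Br)cc(C=O)c1OCC=C | intermediate
3 | 2-(allyloxy)-5-bromo-1-methoxy-3-(2-methoxyethenyl)benzene (E/Z mixture) | COC=Cc1cc(Br)cc(OC)c1OCC=C | intermediate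
4 | 2-[2-(allyloxy)-5-bromo-3-methoxyphenyl]acetaldehyde | O=CCc1cc(Br)cc(OC)c1OCC=C | intermediate
5 | 2-[2-(allyloxy)-5-bromo-3-methoxyphenyl]acetic acid | OC(=O)Cc1cc(Br)cc(OC)c1OCC=C | intermediate
6 | (S)-4-benzyloxazolidin-2-one | O=C1N[C@@H](Cc2ccccc2)CO1 | starting material
7 | 2-[2-(allyloxy)-5-bromo-3-methoxyphenyl]acetic pivalic anhydride | CC(C)(C)C(=O)OC(=O)Cc1cc(Br)cc(OC)c1OCC=C | intermediate
8 | (S)-3-{2-[2-(allyloxy)-5-bromo-3-methoxyphenyl]acetyl}-4-benzyloxazolidin-2-one | O=C(Cc1cc(Br)cc(OC)c1OCC=C)N1[C@@H](Cc2ccccc2)COC1=O | intermediate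
9 | 4-(benzyloxy)-3-methoxybenzaldehyde | COc1cc(C=O)ccc1OCc1ccccc1 | starting material
10 | dibutylboron (Z)-enolate of 8 | CCCCB(CCCC)O/C(=C\c1cc(Br)cc(OC)c1OCC=C)N1[C@@H](Cc2ccccc2)COC1=O | intermediate
11 | (S)-3-[(2S,3S)-2-[2-(allyloxy)-5-bromo-3-methoxyphenyl]-3-[4-(benzyloxy)-3-methoxyphenyl]-3-hydroxypropanoyl]-4-benzyloxazolidin-2-one | C=CCOc1c(OC)cc(Br)cc1[C@H](C(=O)N1[C@@H](Cc2ccccc2)COC1=O)[C@@H](c1ccc(OCc2ccccc2)c(OC)c1)O | intermediate
12 | (1S,2R)-2-[2-(allyloxy)-5-bromo-3-methoxyphenyl]-1-[4-(benzyloxy)-3-methoxyphenyl]propane-1,3-diol | C=CCOc1c(OC)cc(Br)cc1[C@H](CO)[C@@H](c1ccc(OCc2ccccc2)c(OC)c1)O | intermediate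
13 | 4-bromo-2-[(1S,2R)-1-[4-(benzyloxy)-3-methoxyphenyl]-1,3-dihydroxypropan-2-yl]-6-methoxyphenol | Oc1c(OC)cc(Br)cc1[C@H](CO)[C@@H](c1ccc(OCc2ccccc2)c(OC)c1)O | intermediate
14 | [(2S,3R)-2-[4-(benzyloxy)-3-methoxyphenyl]-5-bromo-7-methoxy-2,3-dihydro-1-benzofuran-3-yl]methanol | Brc1cc(OC)c2c(c1)[C@H](CO)[C@@H](c1ccc(OCc3ccccc3)c(OC)c1)O2 | intermediate
15 | {[(2S,3R)-2-[4-(benzyloxy)-3-methoxyphenyl]-5-bromo-7-methoxy-2,3-dihydro-1-benzofuran-3-yl]methoxy}(tert-butyl)diphenylsilane | Brc1cc(OC)c2c(c1)[C@H](CO[Si](c1ccccc1)(c1ccccc1)C(C)(C)C)[C@@H](c1ccc(OCc3ccccc3)c(OC)c1)O2 | intermediate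
16 | (R)-epichlorohydrin, (R)-2-(chloromethyl)oxirane | ClC[C@H]1CO1 | starting material
17 | diethyl malonate | CCOC(=O)CC(=O)OCC | starting material
18 | ethyl (1S,5R)-2-oxo-3-oxabicyclo[3.1.0]hexane-1-carboxylate | O=C1OC[C@@H]2C[C@]12C(=O)OCC | intermediate
19 | [(2S,3R)-2-[4-(benzyloxy)-3-methoxyphenyl]-3-{[(tert-butyldiphenylsilyl)oxy]methyl}-7-methoxy-2,3-dihydro-1-benzofuran-5-yl]magnesium bromide | Br[Mg]c1cc(OC)c2c(c1)[C@H](CO[Si](c1ccccc1)(c1ccccc1)C(C)(C)C)[C@@H](c1ccc(OCc3ccccc3)c(OC)c1)O2 | intermediate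
20 | ethyl (4R)-4-{[(2S,3R)-2-[4-(benzyloxy)-3-methoxyphenyl]-3-{[(tert-butyldiphenylsilyl)oxy]methyl}-7-methoxy-2,3-dihydro-1-benzofuran-5-yl]methyl}-2-oxooxolane-3-carboxylate (C3 epimers) | CCOC(=O)C1C(=O)OC[C@@H]1Cc1cc(OC)c2c(c1)[C@H](CO[Si](c1ccccc1)(c1ccccc1)C(C)(C)C)[C@@H](c1ccc(OCc3ccccc3)c(OC)c1)O2 | intermediate
21 | (4R)-4-{[(2S,3R)-2-[4-(benzyloxy)-3-methoxyphenyl]-3-{[(tert-butyldiphenylsilyl)oxy]methyl}-7-methoxy-2,3-dihydro-1-benzofuran-5-yl]methyl}oxolan-2-one | O=C1C[C@@H](Cc2cc(OC)c3c(c2)[C@H](CO[Si](c2ccccc2)(c2ccccc2)C(C)(C)C)[C@@H](c2ccc(OCc4ccccc4)c(OC)c2)O3)CO1 | intermediate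
22 | methyl 4-hydroxy-3-methoxybenzoate (methyl vanillate) | COC(=O)c1ccc(O)c(OC)c1 | starting material
23 | (R)-4-benzyl-3-(chloroacetyl)oxazolidin-2-one | O=C(CCl)N1[C@H](Cc2ccccc2)COC1=O | starting material
24 | methyl 4-{2-[(4R)-4-benzyl-2-oxooxazolidin-3-yl]-2-oxoethoxy}-3-methoxybenzoate | COC(=O)c1ccc(OCC(=O)N2[C@H](Cc3ccccc3)COC2=O)c(OC)c1 | intermediate
25 | dibutylboron (Z)-enolate of 24 | CCCCB(CCCC)O/C(=C\Oc1ccc(cc1OC)C(=O)OC)N1[C@H](Cc2ccccc2)COC1=O | intermediate
26 | methyl 4-{[(2R,3S)-1-[(4R)-4-benzyl-2-oxooxazolidin-3-yl]-3-[4-(benzyloxy)-3-methoxyphenyl]-3-hydroxy-1-oxopropan-2-yl]oxy}-3-methoxybenzoate | COc1cc([C@H](O)[C@H](C(=O)N2[C@H](Cc3ccccc3)COC2=O)Oc2ccc(cc2OC)C(=O)OC)ccc1OCc1ccccc1 | intermediate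
27 | methyl 4-{[(1S,2S)-1-[4-(benzyloxy)-3-methoxyphenyl]-1,3-dihydroxypropan-2-yl]oxy}-3-methoxybenzoate | COc1cc([C@H](O)[C@H](CO)Oc2ccc(cc2OC)C(=O)OC)ccc1OCc1ccccc1 | intermediate
28 | methyl 4-{[(1S,2S)-1-[4-(benzyloxy)-3-methoxyphenyl]-3-[(tert-butyldimethylsilyl)oxy]-1-hydroxypropan-2-yl]oxy}-3-methoxybenzoate | COc1cc([C@H](O)[C@H](CO[Si](C)(C)C(C)(C)C)Oc2ccc(cc2OC)C(=O)OC)ccc1OCc1ccccc1 | intermediate
29 | methyl 4-{[(1R,2S)-1-[4-(benzyloxy)-3-methoxyphenyl]-3-[(tert-butyldimethylsilyl)oxy]-1-[(4-nitrobenzoyl)oxy]propan-2-yl]oxy}-3-methoxybenzoate | COc1cc([C@@H](OC(=O)c2ccc(cc2)[N+](=O)[O-])[C@H](CO[Si](C)(C)C(C)(C)C)Oc2ccc(cc2OC)C(=O)OC)ccc1OCc1ccccc1 | intermediate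
30 | methyl 4-{[(1R,2S)-1-[4-(benzyloxy)-3-methoxyphenyl]-3-[(tert-butyldimethylsilyl)oxy]-1-hydroxypropan-2-yl]oxy}-3-methoxybenzoate | COc1cc([C@@H](O)[C@H](CO[Si](C)(C)C(C)(C)C)Oc2ccc(cc2OC)C(=O)OC)ccc1OCc1ccccc1 | intermediate
31 | methyl 4-{[(1R,2S)-1-[4-(benzyloxy)-3-methoxyphenyl]-1,3-bis[(tert-butyldimethylsilyl)oxy]propan-2-yl]oxy}-3-methoxybenzoate | COc1cc([C@@H](O[Si](C)(C)C(C)(C)C)[C@H](CO[Si](C)(C)C(C)(C)C)Oc2ccc(cc2OC)C(=O)OC)ccc1OCc1ccccc1 | intermediate
32 | (4-{[(1R,2S)-1-[4-(benzyloxy)-3-methoxyphenyl]-1,3-bis[(tert-butyldimethylsilyl)oxy]propan-2-yl]oxy}-3-methoxyphenyl)methanol | COc1cc([C@@H](O[Si](C)(C)C(C)(C)C)[C@H](CO[Si](C)(C)C(C)(C)C)Oc2ccc(CO)cc2OC)ccc1OCc1ccccc1 | intermediate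
33 | 4-(bromomethyl)-1-{[(1R,2S)-1-[4-(benzyloxy)-3-methoxyphenyl]-1,3-bis[(tert-butyldimethylsilyl)oxy]propan-2-yl]oxy}-2-methoxybenzene | COc1cc([C@@H](O[Si](C)(C)C(C)(C)C)[C@H](CO[Si](C)(C)C(C)(C)C)Oc2ccc(CBr)cc2OC)ccc1OCc1ccccc1 | intermediate
34 | lithium enolate of 21 | [Li]OC1=C[C@@H](Cc2cc(OC)c3c(c2)[C@H](CO[Si](c2ccccc2)(c2ccccc2)C(C)(C)C)[C@@H](c2ccc(OCc4ccccc4)c(OC)c2)O3)CO1 | intermediate
35 | (3R,4R)-3-[(4-{[(1R,2S)-1-[4-(benzyloxy)-3-methoxyphenyl]-1,3-bis[(tert-butyldimethylsilyl)oxy]propan-2-yl]oxy}-3-methoxyphenyl)methyl]-4-{[(2S,3R)-2-[4-(benzyloxy)-3-methoxyphenyl]-3-{[(tert-butyldiphenylsilyl)oxy]methyl}-7-methoxy-2,3-dihydro-1-benzofuran-5-yl]methyl}oxolan-2-one | COc1cc([C@@H](O[Si](C)(C)C(C)(C)C)[C@H](CO[Si](C)(C)C(C)(C)C)Oc2ccc(C[C@H]3C(=O)OC[C@@H]3Cc3cc(OC)c4c(c3)[C@H](CO[Si](c3ccccc3)(c3ccccc3)C(C)(C)C)[C@@H](c3ccc(OCc5ccccc5)c(OC)c3)O4)cc2OC)ccc1OCc1ccccc1 | intermediate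
36 | (3R,4R)-3-[(4-{[(1R,2S)-1-[4-(benzyloxy)-3-methoxyphenyl]-1,3-dihydroxypropan-2-yl]oxy}-3-methoxyphenyl)methyl]-4-{[(2S,3R)-2-[4-(benzyloxy)-3-methoxyphenyl]-3-(hydroxymethyl)-7-methoxy-2,3-dihydro-1-benzofuran-5-yl]methyl}oxolan-2-one | COc1cc([C@@H](O)[C@H](CO)Oc2ccc(C[C@H]3C(=O)OC[C@@H]3Cc3cc(OC)c4c(c3)[C@H](CO)[C@@H](c3ccc(OCc5ccccc5)c(OC)c3)O4)cc2OC)ccc1OCc1ccccc1 | intermediate
37 | CNP0298853.1, (3R,4R)-3-[(4-{[(1R,2S)-1,3-dihydroxy-1-(4-hydroxy-3-methoxyphenyl)propan-2-yl]oxy}-3-methoxyphenyl)methyl]-4-{[(2S,3R)-2-(4-hydroxy-3-methoxyphenyl)-3-(hydroxymethyl)-7-methoxy-2,3-dihydro-1-benzofuran-5-yl]methyl}oxolan-2-one | COc1cc([C@@H](O)[C@H](CO)Oc2ccc(C[C@H]3C(=O)OC[C@@H]3Cc3cc(OC)c4c(c3)[C@H](CO)[C@@H](c3ccc(O)c(OC)c3)O4)cc2OC)ccc1O | target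

**Step count**

Total: 24 steps (the six intermediates that are not isolated are not counted as steps).
Longest linear sequence: 14 steps (steps 1–9, 11, 12, 22–24).

**Steps most likely to fail, with fallbacks**

Step 17. The alkoxyphosphonium ion sits on a benzylic carbon bearing a para-alkoxyaryl group. It may ionise before the carboxylate arrives, which would erode the inversion at C7, or it may eliminate towards the enol ether. Fallback: starting from 28, the carbinol is oxidised with Dess–Martin periodinane (NaHCO3, CH2Cl2) to the aryl ketone methyl 4-{[(2S)-1-[4-(benzyloxy)-3-methoxyphenyl]-3-[(tert-butyldimethylsilyl)oxy]-1-oxopropan-2-yl]oxy}-3-methoxybenzoate F1. This is reduced at once with Zn(BH4)2 in ether at low temperature. Chelation of zinc between the carbonyl oxygen and the C8 aryloxy oxygen (assisted by the ortho methoxy group of ring B) should deliver hydride anti to the CH2OSi group and give the erythro alcohol, so the sequence rejoins the route at 30. Inversion by substitution is replaced by an oxidation–reduction pair under substrate control.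

Step 11. Magnesium insertion into a functionalised, electron-rich aryl bromide may be sluggish or accompanied by homocoupling and protonation. The Grignard reagent may also add to the lactone or ester carbonyl of 18 in competition with cyclopropane opening. Fallback: starting from 15, bromine–lithium exchange (n-BuLi, THF, −78 °C) and quenching with DMF give the aldehyde (2S,3R)-2-[4-(benzyloxy)-3-methoxyphenyl]-3-{[(tert-butyldiphenylsilyl)oxy]methyl}-7-methoxy-2,3-dihydro-1-benzofuran-5-carbaldehyde F2. Stobbe condensation with dimethyl succinate (KOt-Bu, t-BuOH) gives the (E)-arylidene half-ester (3E)-4-aryl-3-(methoxycarbonyl)but-3-enoic acid F3. Asymmetric hydrogenation with [Rh(cod)2]BF4 and a chiral bisphosphine such as MOD-DIOP, in the enantiomeric form that delivers the R acid, gives (3R)-4-aryl-3-(methoxycarbonyl)butanoic acid F4. Reduction of the methyl ester in the presence of the carboxylate salt with Ca(BH4)2 (from CaCl2 and NaBH4 in ethanol) and acidification close the lactone, rejoining the route at 21. The lactone stereocentre then comes from catalyst control and no organomagnesium species is needed.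

Step 8. The C2 cation may fragment with loss of formaldehyde to a stilbene, may be captured intermolecularly by an electron-rich arene, or the cis isomer may fail to equilibrate fully to trans. Fallback: starting from 12, the primary hydroxyl is silylated first (TBDPSCl, imidazole) to give (1S,2R)-2-[2-(allyloxy)-5-bromo-3-methoxyphenyl]-1-[4-(benzyloxy)-3-methoxyphenyl]-3-[(tert-butyldiphenylsilyl)oxy]propan-1-ol F5. Deallylation with Pd(PPh3)4 and morpholine gives the phenol 4-bromo-2-[(1S,2R)-1-[4-(benzyloxy)-3-methoxyphenyl]-3-[(tert-butyldiphenylsilyl)oxy]-1-hydroxypropan-2-yl]-6-methoxyphenol F6. The same acid-mediated phenol capture on F6 gives the silyl ether directly, rejoining the route at 15. Because the γ-oxygen no longer carries a proton, expulsion of formaldehyde from the cation is disfavoured, and the bulkier C3 substituent should reinforce the trans preference; the substrate and the order of protection and ring closure are changed, not merely the acid.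

Further compounds
F1 | step 17 | methyl 4-{[(2S)-1-[4-(benzyloxy)-3-methoxyphenyl]-3-[(tert-butyldimethylsilyl)oxy]-1-oxopropan-2-yl]oxy}-3-methoxybenzoate | COc1cc(C(=O)[C@H](CO[Si](C)(C)C(C)(C)C)Oc2ccc(cc2OC)C(=O)OC)ccc1OCc1ccccc1
F2 | step 11 | (2S,3R)-2-[4-(benzyloxy)-3-methoxyphenyl]-3-{[(tert-butyldiphenylsilyl)oxy]methyl}-7-methoxy-2,3-dihydro-1-benzofuran-5-carbaldehyde | O=Cc1cc(OC)c2c(c1)[C@H](CO[Si](c1ccccc1)(c1ccccc1)C(C)(C)C)[C@@H](c1ccc(OCc3ccccc3)c(OC)c1)O2
F3 | step 11 | (3E)-4-[(2S,3R)-2-[4-(benzyloxy)-3-methoxyphenyl]-3-{[(tert-butyldiphenylsilyl)oxy]methyl}-7-methoxy-2,3-dihydro-1-benzofuran-5-yl]-3-(methoxycarbonyl)but-3-enoic acid | OC(=O)C/C(=C\c1cc(OC)c2c(c1)[C@H](CO[Si](c1ccccc1)(c1ccccc1)C(C)(C)C)[C@@H](c1ccc(OCc3ccccc3)c(OC)c1)O2)C(=O)OC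
F4 | step 11 | (3R)-4-[(2S,3R)-2-[4-(benzyloxy)-3-methoxyphenyl]-3-{[(tert-butyldiphenylsilyl)oxy]methyl}-7-methoxy-2,3-dihydro-1-benzofuran-5-yl]-3-(methoxycarbonyl)butanoic acid | OC(=O)C[C@@H](Cc1cc(OC)c2c(c1)[C@H](CO[Si](c1ccccc1)(c1ccccc1)C(C)(C)C)[C@@H](c1ccc(OCc3ccccc3)c(OC)c1)O2)C(=O)OC
F5 | step 8 | (1S,2R)-2-[2-(allyloxy)-5-bromo-3-methoxyphenyl]-1-[4-(benzyloxy)-3-methoxyphenyl]-3-[(tert-butyldiphenylsilyl)oxy]propan-1-ol | C=CCOc1c(OC)cc(Br)cc1[C@H](CO[Si](c1ccccc1)(c1ccccc1)C(C)(C)C)[C@@H](c1ccc(OCc2ccccc2)c(OC)c1)O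
F6 | step 8 | 4-bromo-2-[(1S,2R)-1-[4-(benzyloxy)-3-methoxyphenyl]-3-[(tert-butyldiphenylsilyl)oxy]-1-hydroxypropan-2-yl]-6-methoxyphenol | Oc1c(OC)cc(Br)cc1[C@H](CO[Si](c1ccccc1)(c1ccccc1)C(C)(C)C)[C@@H](c1ccc(OCc2ccccc2)c(OC)c1)O
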